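If the target reading of a run stops moving once the starting material reading is gone, the clock has nothing more to tell, and the thing to watch is a ratio. In the spring run the starting material reads 0.8% at 0.417 h; the target reads 79.9% there and 80.8% at 3.00 h, a step inside the scatter of 1 percentage point. The other runs flatten in the same way, so I read the flasks at 4.0 h from plateaus, although no run was followed that far.

| flask | starting material | reagent | second substrate | remark | time |
|---|---|---|---|---|---|
| dusk | 0.0073 M | 0.030 M | 4 mM | run made earlier |  |
| spring | 0.013 M | 0.030 M | 4 mM | run made earlier |  |
| summer | 0.021 M | 0.030 M | 4 mM | run made earlier |  |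
| noon | 0.020 M | 0.078 M | 4 mM | run made earlier |  |
| beta | 0.020 M | 0.0300 M | 4.00 mM |  | 4.0 h |
| alpha | 0.020 M | 0.0600 M | 4.00 mM |  | 4.0 h |
| gamma | 0.020 M | 0.120 M | 2.50 mM |  | 4.0 h |
| eta | 0.010 M | 0.0300 M | 4.00 mM |  | 4.0 h |
| theta | 0.0060 M | 0.100 M | 2.00 mM |  | 4.0 h |
| delta | 0.030 M | 0.0500 M | 4.00 mM |  | 4.0 h |

- dusk (time / h: target / %, starting material / %): 0.500: 85.3, 0; 1.00: 86.2, 1.6; 1.50: 87.0, 0; 2.50: 87.0, 0; 3.00: 85.7, 0
- spring (time / h: target / %, starting material / %): 0.250: 76.6, 7.5; 0.417: 79.9, 0.8; 0.833: 78.6, 0; 1.33: 81.3, 0; 3.00: 80.8, 0
- summer (time / h: target / %, starting material / %): 0.250: 66.7, 8.5; 0.417: 68.5, 1.2; 0.833: 71.1, 0; 1.33: 68.7, 0; 3.00: 70.5, 1.1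
- noon (time / h: target / %, starting material / %): 0.250: 90.1, 1.7; 0.417: 89.4, 0; 0.833: 91.0, 0.3; 1.33: 89.2, 0; 3.00: 88.3, 0.2

(standard deviation of a reading: 1 percentage point)



* the flasks by amount of target, in percent of the starting material charged, highest first, at 4.0 h (beta / alpha / gamma / eta / theta / delta)
* the amount of target, in percent of the starting material charged of the flask you put first, at 4.0 h
* the amount of target, in percent of the starting material charged of the flask you put last, at 4.0 h

Each plateau is a share. Starting material either meets reagent and gives target, or it is lost. If each loss also takes starting material, dividing the rate of loss by the rate of capture cancels c(starting material), and time drops out with it. What remains I call the loss ratio w, the inverse of a selectivity factor: the share of starting material not found as target over the share found as target. Capture goes with c(reagent), and I take its mean over the run: the reagent charge minus half of the starting material charge, assuming one reagent is used per target. I take the loss as linear in the charges, so w times mean reagent should equal s·c(starting material) + g·c(second substrate).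

The dusk plateau averages 86.2%, which makes that product 4.20 mM. The summer plateau averages 69.7%, which makes it 8.48 mM. The difference over the difference in charge gives the loss coefficient s = 0.312. The remainder gives g = 0.482, which is a guess, since second substrate stood at 4 mM in all these runs. The noon run was not used, so it is a check: the rule gives 89.3% against a plateau of 89.6%.

For theta, w is 0.0292, so I expect 97.2% of target. For beta, w is 0.408, so I expect 71.0%. My ratio rises from theta through gamma, alpha, eta and delta to beta.

The forecast gives the same order, theta > gamma > alpha > eta > delta > beta, with 96.5% for theta and 70.5% for beta, both a little below mine, and it reads the runs thus: “each plateau is a selectivity, not a rate”.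

The simulation gives theta > gamma > alpha > eta > delta > beta, with 97.3% for the first flask and 72.5% for the last.

    starting material + reagent → target (k = 0.140 /M/s)
    second substrate + reagent → second product (k = 0.570 /M/s)
    starting material + second substrate → cross product (k = 0.400 /M/s)
    starting material + target → side product (k = 0.0360 /M/s)

The target found in beta makes w 0.379, against my 0.408. The main reason for beta's shortfall is the step from starting material and target to side product: with that step taken away, beta holds 93.8% of target instead of 72.5%. The length of the run is not what to watch: ten times the run length changes nothing in beta. For the neighbour of beta charged with 0.075 M of reagent, the same s and g give w = 0.126 and 88.8% of target; the simulation gives 89.8%.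

Readings and results were computed for an exercise, noise included.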